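## Structural features

The target is a 2,3-dihydro-1,4-benzodioxine: a benzene ring (ring A) fused to a 1,4-dioxane (ring B). C2 carries a free 4-hydroxy-3-methoxyphenyl group (ring C), C3 a hydroxymethyl group and C6 of ring A an E-propenoic acid. O1 is para and O4 is meta to the acid side chain, so the two catechol oxygens of ring A are not equivalent and each must be joined to the right sp3 carbon. C2 and C3 are adjacent stereocentres, both R, with the aryl and hydroxymethyl groups trans and both equatorial on the half-chair. The fragile elements are the C2–O1 bond, the conjugated acid and the C3–H. The C2–O1 bond is a benzylic aryl ether para to a free phenol and can ionise under acid or base. The acid cannot be carried through hydride, organomagnesium or hydrogenation steps. The C3–H becomes activated whenever C2 is trigonal. The difficulty lies less in the carbon skeleton than in fixing the absolute configuration at C3, the trans relationship at C2 and the O1/O4 regiochemistry together. The key step uses the para-hydroxyl of ring C, which makes C2 the terminus of a para-quinone methide, and the ring A oxygen O1, which is held five atoms away through O4–C3. C2 can therefore be left uncontrolled until ring B closes, and C3 alone, taken from the chiral pool, decides the outcome.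

## Logic of the disconnections

**18 to 16.** The Cα=Cβ bond of the propenoic acid on C6 is cut, which leads back to the C6 aldehyde. The acid is the one group that clashes with every earlier reagent, so it is added last, and the E geometry is the thermodynamic outcome of a decarboxylative condensation. The gain is a formyl group in place of an unsaturated acid. The forward step must tolerate a free phenol and a primary alcohol, with base mild enough not to open C2–O1.

**16 to 15.** No skeletal bond is cut. The formyl carbon returns to a cyclic acetal and the C3 hydroxymethyl to its tert-butyl ether. Both masks resist hydride, organomagnesium reagents and hydrogenolysis, and both fall in one acidic operation. The forward step needs acid strong enough for the ether that leaves ring B closed.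

**15 to 13.** The O1–C2 bond is cut; this is the strategic disconnection. It removes ring B and the C2 stereocentre at once, leaving an acyclic ether with one controlled stereocentre and a carbinol carbon whose configuration is irrelevant. The forward step must deliver trans selectivity against C3, O- rather than C-alkylation of ring A, no tautomerisation of the trigonal intermediate and survival of the acid-labile masks.

**13 to 12.** The two phenolic O–benzyl bonds are cut. Both phenols are needed free only in step 8 (ring C to expel water, ring A as the nucleophile) and must be silent towards the organometallic step before it. The forward hydrogenolysis must spare the benzylic C–OH bond and the benzylic acetal.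

**12 to 7 and 9 (through 10 and 11).** The bond between the carbinol carbon (the future C2) and ring C is cut. Ring C then arrives as a nucleophile on an aldehyde-level carbon, and no stereocontrol is asked for because step 8 erases that centre. The molecule splits into a ring C bromide and a ring A–C3 ester with one stereocentre. Aldehyde 10 is α-aryloxy and epimerisable, so it must be generated and consumed cold without isolation.

**7 to 4 and 6.** The O4–C3 bond is cut. An aryl ether at a stereocentre is made reliably with inversion from a secondary alcohol, and 6 has only one free phenol, so the O1/O4 question is settled by the choice of 5. C3 is traced to a chiral-pool hydroxy ester. The forward step needs clean SN2 inversion without elimination towards the β-alkoxy acrylate.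

**4 to 3 to 1.** The C3–O bond is traced to the C–N bond of 1 and the ester O–CH3 bond is cut. Compound 1 is a cheap single enantiomer that already carries the tert-butyl ether needed later. The forward steps need overall retention at the α-carbon and no acid strong enough to strip the ether.

**6 to 5 and 9 to 8.** The acetal C–O bonds and one O–benzyl bond are cut. Placing the acetal before the ether coupling keeps acid away from both the stereocentre and the tert-butyl ether. Both forward steps are routine protections.

## Other disconnections considered

**Alternative 1:** The cut runs through C2–C3 and O1–C2 together, leading back to the ring A aryloxyacetaldehyde A2 and vanillin acetate A3. In the forward step a chiral primary amine salt would condense A2 with A3 to an α-aryloxy enal. The iminium ion of that enal would accept O1 at C2 in a 6-endo-trig oxa-Michael addition, and protonation of the resulting enamine would set C3, giving A1.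
- In favour: both stereocentres and ring B would come from achiral pieces in one catalytic operation. The side chain is already present as its ester. The formyl-bearing C3 can epimerise, so the trans ring is within reach by equilibration.
- Against: A2 requires alkylation of the less acidic, meta hydroxyl of its catechol precursor and would sit largely as a cyclic hemiacetal. A2 is enolisable and prone to self-condensation, while A3 is an electron-rich, sluggish acceptor. The α-oxygenated, β-aryl enal is a deactivated Michael acceptor, and oxa-Michael additions revert, so the enantiomeric purity at C2 would rest on a reversible step. The later hydride reduction next to an enoate and the saponification of two esters put base on a free para-hydroxybenzyl ether.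
- Comparison: mechanistically the two plans are equal in closing ring B by adding O1 to C2 of a conjugated acceptor and in relying on the trans preference. Alternative 1 is better on convergence and step economy and needs no hydrogenolysis. The chosen plan is better on absolute configuration (C3 from the chiral pool, C2 by substrate control) and on O1/O4 regiochemistry, which the choice of 5 fixes.

**Alternative 2:** The cut removes C3 altogether (O4–C3 and C2–C3), leading back to the 2-aryl-1,3-benzodioxole A5 and tert-butyl diazoacetate A6. In the forward step a carbene from A6, made with Rh2(OAc)4 or Cu(acac)2, would add to O4. The oxonium ylide would then undergo a [1,2]-Stevens shift of the acetal carbon, expanding the five-membered ring to A4 (2R,3S by the CIP rules, the same trans arrangement in space).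
- In favour: A5 is one acetalisation away from simple materials, and a single step would form one C–O bond, one C–C bond and ring B.
- Against: O4 and O1 are both weakly nucleophilic aryl ether oxygens, distinguished only by being meta or para to the ester. Cyclopropanation of the electron-rich arenes, insertion into the acetal C–H and carbene dimerisation compete. A5 is racemic at the acetal carbon, and the shift passes through a radical or ion pair, so both relative and absolute control would have to come from a catalyst that may already have left the ylide. After A4 the two esters must be told apart before the aldehyde and the acid can be made.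
- Comparison: alternative 2 is better on the brevity of ring construction and on avoiding a benzylic carbinol. It is equal in the end-game, since both plans finish from a C6 aldehyde. It is weaker on stereocontrol and on chemoselectivity, where the chosen plan asks only for a diastereoselective closure next to a fixed centre. It also carries a diazo ester, whereas the chosen plan only generates a transient aliphatic diazonium ion in water.

**Alternative 3:** The cut is at O1–C8a, the aryl ether bond on ring A, leading back to the benzylic alcohol A8 with both stereocentres already in place on a meta-oxygenated phenol. In the forward step PhI(OAc)2 would oxidise the phenol, the benzylic hydroxyl would attack the ring carbon para to the phenol oxygen, and tautomerisation would give A7. The C6 hydroxyl would then be turned into the acid by sulfonylation and a Heck coupling.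
- In favour: C2 is never ionised, so the closure is stereospecific, cannot disturb C3 and could deliver a cis ring equally well. It is also acid-free.
- Against: A8 needs both stereocentres set beforehand, so a carbinol mixture such as 12 could not be used. The ortho position between the two oxygens offers a competing six-membered closure. A7 is a hydroquinone monoether, more easily oxidised than A8, so over-oxidation threatens, as does oxidation of the electron-rich benzylic alcohol. The end-game adds sulfonylation, coupling and removal of a sulfonate and a pivalate.
- Comparison: alternative 3 is better on the stereochemical integrity of the closure itself. It is equal in closing the same ring B through one C–O bond. The chosen plan is better on the simplicity of its precursor (one controlled centre instead of two), on chemoselectivity and on step count after ring closure.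

Key step: step 8

Assumption: ring B is numbered O1–C2(aryl)–C3(CH2OH)–O4 with O1 para to the side chain of ring A. Compounds 12 and 13 are carried as mixtures of carbinol epimers, which step 8 makes equivalent. The serine-derived carbon keeps one spatial arrangement from 7 onwards, although its CIP label reads S in 14.

## Route

Step 1
Reactants: 1 O-tert-butyl-L-serine
Product: 3 (S)-3-tert-butoxy-2-hydroxypropanoic acid, via alpha-lactone 2 (not isolated)
Conditions: NaNO2, 0.5 M aq. H2SO4, 0 °C → rt
Reagents that add atoms: water, O
Why: Diazotisation of an α-amino acid; the neighbouring carboxylate displaces nitrogen with inversion to give 2 and water opens it with a second inversion, so the S configuration should be retained, and the tert-butyl ether tolerates cold dilute aqueous acid.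

Step 2
Reactants: 3 (S)-3-tert-butoxy-2-hydroxypropanoic acid
Product: 4 methyl (S)-3-tert-butoxy-2-hydroxypropanoate
Conditions: MeI, KHCO3, DMF, rt
Reagents that add atoms: iodomethane, CI
Why: SN2 O-alkylation of the carboxylate; the weak base leaves the secondary hydroxyl and the α-stereocentre alone, and no acid touches the tert-butyl ether.

Step 3
Reactants: 5 4-(benzyloxy)-3-hydroxybenzaldehyde
Product: 6 2-(benzyloxy)-5-(1,3-dioxolan-2-yl)phenol
Conditions: HOCH2CH2OH, p-TsOH·H2O (cat.), toluene, reflux with azeotropic removal of water; Et3N quench
Reagents that add atoms: ethylene glycol, OCCO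
Why: Acid-catalysed acetalisation driven by water removal; done at this stage, the only acid-catalysed protection is carried out before the stereocentre and the tert-butyl ether are in the molecule.

Step 4
Reactants: 4 methyl (S)-3-tert-butoxy-2-hydroxypropanoate; 6 2-(benzyloxy)-5-(1,3-dioxolan-2-yl)phenol
Product: 7 methyl (R)-2-[2-(benzyloxy)-5-(1,3-dioxolan-2-yl)phenoxy]-3-tert-butoxypropanoate
Conditions: PPh3, DIAD, THF, 0 °C → rt
Reagents that add atoms: none
Why: Mitsunobu etherification of an α-hydroxy ester with a phenol; the phenoxide displaces the alkoxyphosphonium group by SN2, so C3 should be inverted from S to R, and the single free hydroxyl of 6 places the ether on the oxygen meta to the masked aldehyde (the future O4).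

Step 5
Reactants: 8 4-bromo-2-methoxyphenol
Product: 9 1-(benzyloxy)-4-bromo-2-methoxybenzene
Conditions: BnBr, K2CO3, DMF, rt
Reagents that add atoms: benzyl bromide, BrCc1ccccc1
Why: Williamson ether synthesis on a phenoxide; the benzyl ether makes the bromide fit for magnesium insertion and is removed together with the ring A benzyl group later.

Step 6
Reactants: 7 methyl (R)-2-[2-(benzyloxy)-5-(1,3-dioxolan-2-yl)phenoxy]-3-tert-butoxypropanoate; 9 1-(benzyloxy)-4-bromo-2-methoxybenzene
Product: 12 (2R)-1-[4-(benzyloxy)-3-methoxyphenyl]-2-[2-(benzyloxy)-5-(1,3-dioxolan-2-yl)phenoxy]-3-tert-butoxypropan-1-ol as a mixture of C1 epimers, via alpha-aryloxy aldehyde 10 (not isolated), via aryl Grignard reagent 11 (not isolated)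
Conditions: 9, Mg, THF, reflux; separately 7, iBu2AlH (1.05 equiv), CH2Cl2, –78 °C; then 11, –78 → 0 °C; aq. KNaC4H4O6
Reagents that add atoms: none
Why: Tandem partial reduction and Grignard addition; the aluminium hemiacetal formed at –78 °C releases 10 only in the presence of 11, so the epimerisable α-aryloxy aldehyde should not accumulate, and the new carbinol centre may form unselectively because step 8 erases it.

Step 7
Reactants: 12 (2R)-1-[4-(benzyloxy)-3-methoxyphenyl]-2-[2-(benzyloxy)-5-(1,3-dioxolan-2-yl)phenoxy]-3-tert-butoxypropan-1-ol
Product: 13 (2R)-3-tert-butoxy-2-[5-(1,3-dioxolan-2-yl)-2-hydroxyphenoxy]-1-(4-hydroxy-3-methoxyphenyl)propan-1-ol as a mixture of C1 epimers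
Conditions: H2 (1 atm), 10% Pd/C, EtOAc, rt; filtered and used at once
Reagents that add atoms: none
Why: Hydrogenolysis of two aryl benzyl ethers, which cleave faster than a benzylic alcohol or a benzylic acetal in a neutral aprotic medium; the tert-butyl ether and the stereocentre are not affected.

Step 8
Reactants: 13 (2R)-3-tert-butoxy-2-[5-(1,3-dioxolan-2-yl)-2-hydroxyphenoxy]-1-(4-hydroxy-3-methoxyphenyl)propan-1-ol
Product: 15 4-[(2R,3R)-3-(tert-butoxymethyl)-6-(1,3-dioxolan-2-yl)-2,3-dihydro-1,4-benzodioxin-2-yl]-2-methoxyphenol, via para-quinone methide 14 (not isolated)
Conditions: CSA (0.1 equiv), 4 Å MS, CH2Cl2, –20 → 0 °C; Et3N quench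
Reagents that add atoms: none
Why: The acid protonates the benzylic hydroxyl of either epimer of 13 and water leaves with the push of the para-hydroxyl of ring C, giving the planar para-quinone methide 14 (in its O-protonated form), in which the carbinol configuration is erased. The ring A phenol oxygen O1, held five atoms away through O4–C3, then adds to the methide carbon C2 in an intramolecular oxa-Michael (1,6-conjugate) addition that rearomatises ring C and forms the O1–C2 bond; the closest known reaction type is the acid-promoted formation of para-quinone methides from 4-hydroxybenzyl alcohols with capture by a phenol. Ring B closes in the 6-exo-trig mode, since the double bond that is attacked lies outside the new ring. The new stereocentre C2 is controlled by the existing C3 centre: in the chair-like transition state the tert-butoxymethyl group sits equatorial and the aryl group takes the other equatorial site, and because the addition can revert under the acid the ring should also settle thermodynamically as the diequatorial trans isomer, (2R,3R). The step needs O1 to win over every other nucleophile, and the substrate secures this: the ring C phenol cannot reach C2, the primary oxygen is capped as its tert-butyl ether, and C-alkylation of ring A is slower than O-attack at low temperature. C3 should keep its configuration because it lies outside the ionising system, provided that the low temperature and the fast intramolecular capture outrun tautomerisation of 14 to the enol ether. The catalytic amount of sulfonic acid and the sieves, which take up the water set free, are chosen so that the dioxolane and the tert-butyl ether stay in place.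

Step 9
Reactants: 15 4-[(2R,3R)-3-(tert-butoxymethyl)-6-(1,3-dioxolan-2-yl)-2,3-dihydro-1,4-benzodioxin-2-yl]-2-methoxyphenol
Product: 16 (2R,3R)-2-(4-hydroxy-3-methoxyphenyl)-3-(hydroxymethyl)-2,3-dihydro-1,4-benzodioxine-6-carbaldehyde
Conditions: TFA–H2O (9:1), 0 °C → rt; then NaHCO3, aq. MeOH
Reagents that add atoms: water, O
Why: Acid hydrolysis of the acetal and SN1 cleavage of the tert-butyl ether in one operation, with water as the trap for the tert-butyl cation and the bicarbonate wash removing any trifluoroacetate from the primary alcohol; neither stereocentre is touched, and a reversible opening at C2–O1 would return to the trans ring.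

Step 10
Reactants: 16 (2R,3R)-2-(4-hydroxy-3-methoxyphenyl)-3-(hydroxymethyl)-2,3-dihydro-1,4-benzodioxine-6-carbaldehyde
Product: 18 (E)-3-[(2R,3R)-2-(4-hydroxy-3-methoxyphenyl)-3-(hydroxymethyl)-2,3-dihydro-1,4-benzodioxin-6-yl]prop-2-enoic acid, via arylidenemalonic acid 17 (not isolated)
Conditions: CH2(CO2H)2, pyridine, piperidine (cat.), 60 °C
Reagents that add atoms: malonic acid, O=C(O)CC(=O)O
Why: Knoevenagel–Doebner condensation; the arylidenemalonic acid 17 loses carbon dioxide in pyridine to give the E acid as the thermodynamic isomer, and free phenols and alcohols are tolerated in this reaction, as in the conversion of hydroxybenzaldehydes into hydroxycinnamic acids.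

## Compound list

1 | O-tert-butyl-L-serine | N[C@@H](COC(C)(C)C)C(=O)O | starting material
2 | (R)-3-(tert-butoxymethyl)oxiran-2-one (alpha-lactone) | O=C1O[C@@H]1COC(C)(C)C | intermediate (not isolated)
3 | (S)-3-tert-butoxy-2-hydroxypropanoic acid | O[C@@H](COC(C)(C)C)C(=O)O | intermediate
4 | methyl (S)-3-tert-butoxy-2-hydroxypropanoate | O[C@@H](COC(C)(C)C)C(=O)OC | intermediate
5 | 4-(benzyloxy)-3-hydroxybenzaldehyde | O=Cc1ccc(OCc2ccccc2)c(O)c1 | starting material
6 | 2-(benzyloxy)-5-(1,3-dioxolan-2-yl)phenol | Oc1cc(C2OCCO2)ccc1OCc1ccccc1 | intermediate
7 | methyl (R)-2-[2-(benzyloxy)-5-(1,3-dioxolan-2-yl)phenoxy]-3-tert-butoxypropanoate | COC(=O)[C@@H](COC(C)(C)C)Oc1cc(C2OCCO2)ccc1OCc1ccccc1 | intermediate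
8 | 4-bromo-2-methoxyphenol | COc1cc(Br)ccc1O | starting material
9 | 1-(benzyloxy)-4-bromo-2-methoxybenzene | COc1cc(Br)ccc1OCc1ccccc1 | intermediate
10 | (R)-2-[2-(benzyloxy)-5-(1,3-dioxolan-2-yl)phenoxy]-3-tert-butoxypropanal | O=C[C@@H](COC(C)(C)C)Oc1cc(C2OCCO2)ccc1OCc1ccccc1 | intermediate (not isolated)
11 | [4-(benzyloxy)-3-methoxyphenyl]magnesium bromide | COc1cc([Mg]Br)ccc1OCc1ccccc1 | intermediate (not isolated)
12 | (2R)-1-[4-(benzyloxy)-3-methoxyphenyl]-2-[2-(benzyloxy)-5-(1,3-dioxolan-2-yl)phenoxy]-3-tert-butoxypropan-1-ol, both C1 epimers | COc1cc(C(O)[C@@H](COC(C)(C)C)Oc2cc(C3OCCO3)ccc2OCc2ccccc2)ccc1OCc1ccccc1 | intermediate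
13 | (2R)-3-tert-butoxy-2-[5-(1,3-dioxolan-2-yl)-2-hydroxyphenoxy]-1-(4-hydroxy-3-methoxyphenyl)propan-1-ol, both C1 epimers | COc1cc(C(O)[C@@H](COC(C)(C)C)Oc2cc(C3OCCO3)ccc2O)ccc1O | intermediate
14 | 4-{(2S)-3-tert-butoxy-2-[5-(1,3-dioxolan-2-yl)-2-hydroxyphenoxy]propylidene}-2-methoxycyclohexa-2,5-dien-1-one | COC1=CC(=C[C@@H](COC(C)(C)C)Oc2cc(C3OCCO3)ccc2O)C=CC1=O | intermediate (not isolated)
15 | 4-[(2R,3R)-3-(tert-butoxymethyl)-6-(1,3-dioxolan-2-yl)-2,3-dihydro-1,4-benzodioxin-2-yl]-2-methoxyphenol | COc1cc([C@H]2Oc3ccc(C4OCCO4)cc3O[C@@H]2COC(C)(C)C)ccc1O | intermediate
16 | (2R,3R)-2-(4-hydroxy-3-methoxyphenyl)-3-(hydroxymethyl)-2,3-dihydro-1,4-benzodioxine-6-carbaldehyde | COc1cc([C@H]2Oc3ccc(C=O)cc3O[C@@H]2CO)ccc1O | intermediate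
17 | 2-{[(2R,3R)-2-(4-hydroxy-3-methoxyphenyl)-3-(hydroxymethyl)-2,3-dihydro-1,4-benzodioxin-6-yl]methylidene}propanedioic acid | COc1cc([C@H]2Oc3ccc(C=C(C(=O)O)C(=O)O)cc3O[C@@H]2CO)ccc1O | intermediate (not isolated)
18 | (E)-3-[(2R,3R)-2-(4-hydroxy-3-methoxyphenyl)-3-(hydroxymethyl)-2,3-dihydro-1,4-benzodioxin-6-yl]prop-2-enoic acid | COc1cc([C@H]2Oc3ccc(/C=C/C(=O)O)cc3O[C@@H]2CO)ccc1O | target

## Step count and least certain steps

Total step count: 10. Longest linear sequence: 8 steps (steps 1, 2, 4, 6, 7, 8, 9 and 10); steps 3 and 5 are side branches.

**Step 8 (key step).** The most likely failure is tautomerisation of the quinone methide to the enol ether before ring closure, which would erase the C3 configuration. This becomes a danger if ionisation is slow enough at low temperature that the mixture has to be warmed. Slow Friedel–Crafts attack by ring A carbon and premature loss of the acetal are secondary concerns.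
Fallback, from 13 back to 15: the three hydroxyls of 13 would be acetylated (Ac2O, pyridine) to the triacetate F1. Treatment with K2CO3 in MeOH–THF at 0 °C should remove the two aryl acetates first. The ring C phenoxide would then expel the benzylic acetate by 1,6-elimination to give 14 without acid, and the ring A phenoxide would close ring B to 15. This is the known base-triggered release of quinone methides from 4-acyloxybenzyl esters.

**Step 6.** Enolisation of the α-aryloxy aldehyde by the basic organomagnesium reagent could erode the configuration at C3. Collapse of the aluminium hemiacetal before the nucleophile arrives could lead to over-reduction.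
Fallback, from 7 back to 12: the ester would be reduced fully with LiBH4 in THF to the primary alcohol F2. Oxidation with Dess–Martin periodinane buffered with NaHCO3 would give aldehyde 10, which would be treated at once with 11 at –78 °C to give 12. The aldehyde would then never meet aluminium alkoxides or excess hydride.

**Step 7.** Hydrogenolysis could go on to cleave the benzylic C–OH bond, which the para oxygen activates, giving the deoxygenated chain.
Fallback, from 12 back to 13: the carbinol would be oxidised with Dess–Martin periodinane to the ketone F3. Both benzyl ethers would then be removed over Pd/C to give the dihydroxy ketone F4, whose para-hydroxyaryl ketone resists hydrogenation. NaBH4 in EtOH at 0 °C would return 13 as an epimer mixture, which is acceptable because step 8 is stereoconvergent.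

**Step 9.** The tert-butyl cation could alkylate the electron-rich ring C. Once the electron-poor aldehyde is unmasked, C2–O1 could also open hydrolytically in the strong aqueous acid.
Fallback, from 15 back to 16: the acetal alone would be hydrolysed with PPTS in acetone–water to the aldehyde F5. The tert-butyl ether would then be cleaved with 85% aqueous H3PO4 in toluene at rt to give 16, a much weaker acid that is known to remove tert-butyl ethers.

**Step 10.** The amine base could open C2–O1 through the ring C phenoxide and add to the resulting methide, and decarboxylation may be slow at the mild temperature chosen to limit this.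
Fallback, from 16 back to 18: a Wittig reaction with Ph3P=CHCO2C(CH3)3 in CH2Cl2 at rt would give the tert-butyl ester F6 as the E isomer under neutral conditions. TFA–CH2Cl2 at 0 °C would then release the acid 18.

## Further compounds

F1 | step 8 | (2R)-1-(4-acetoxy-3-methoxyphenyl)-2-[2-acetoxy-5-(1,3-dioxolan-2-yl)phenoxy]-3-tert-butoxypropyl acetate, both C1 epimers | COc1cc(C(OC(C)=O)[C@@H](COC(C)(C)C)Oc2cc(C3OCCO3)ccc2OC(C)=O)ccc1OC(C)=O
F2 | step 6 | (S)-2-[2-(benzyloxy)-5-(1,3-dioxolan-2-yl)phenoxy]-3-tert-butoxypropan-1-ol | OC[C@@H](COC(C)(C)C)Oc1cc(C2OCCO2)ccc1OCc1ccccc1
F3 | step 7 | (R)-1-[4-(benzyloxy)-3-methoxyphenyl]-2-[2-(benzyloxy)-5-(1,3-dioxolan-2-yl)phenoxy]-3-tert-butoxypropan-1-one | COc1cc(C(=O)[C@@H](COC(C)(C)C)Oc2cc(C3OCCO3)ccc2OCc2ccccc2)ccc1OCc1ccccc1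
F4 | step 7 | (R)-3-tert-butoxy-2-[5-(1,3-dioxolan-2-yl)-2-hydroxyphenoxy]-1-(4-hydroxy-3-methoxyphenyl)propan-1-one | COc1cc(C(=O)[C@@H](COC(C)(C)C)Oc2cc(C3OCCO3)ccc2O)ccc1O
F5 | step 9 | (2R,3R)-3-(tert-butoxymethyl)-2-(4-hydroxy-3-methoxyphenyl)-2,3-dihydro-1,4-benzodioxine-6-carbaldehyde | COc1cc([C@H]2Oc3ccc(C=O)cc3O[C@@H]2COC(C)(C)C)ccc1O
F6 | step 10 | tert-butyl (E)-3-[(2R,3R)-2-(4-hydroxy-3-methoxyphenyl)-3-(hydroxymethyl)-2,3-dihydro-1,4-benzodioxin-6-yl]prop-2-enoate | COc1cc([C@H]2Oc3ccc(/C=C/C(=O)OC(C)(C)C)cc3O[C@@H]2CO)ccc1O
A1 | alternative 1 | methyl (E)-3-[(2R,3S)-2-(4-acetoxy-3-methoxyphenyl)-3-formyl-2,3-dihydro-1,4-benzodioxin-6-yl]prop-2-enoate | COc1cc([C@H]2Oc3ccc(/C=C/C(=O)OC)cc3O[C@@H]2C=O)ccc1OC(C)=O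
A2 | alternative 1 | methyl (E)-3-[4-hydroxy-3-(2-oxoethoxy)phenyl]prop-2-enoate | COC(=O)/C=C/c1ccc(O)c(OCC=O)c1
A3 | alternative 1 | 4-formyl-2-methoxyphenyl acetate (vanillin acetate) | COc1cc(C=O)ccc1OC(C)=O
A4 | alternative 2 | 3-tert-butyl 6-methyl (2R,3S)-2-[4-(tert-butyldimethylsilyloxy)-3-methoxyphenyl]-2,3-dihydro-1,4-benzodioxine-3,6-dicarboxylate | COc1cc([C@H]2Oc3ccc(C(=O)OC)cc3O[C@@H]2C(=O)OC(C)(C)C)ccc1O[Si](C)(C)C(C)(C)C
A5 | alternative 2 | methyl 2-[4-(tert-butyldimethylsilyloxy)-3-methoxyphenyl]-1,3-benzodioxole-5-carboxylate, racemic at the acetal carbon | COC(=O)c1ccc2OC(Oc2c1)c1ccc(O[Si](C)(C)C(C)(C)C)c(OC)c1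
A6 | alternative 2 | tert-butyl diazoacetate | CC(C)(C)OC(=O)C=[N+]=[N-]
A7 | alternative 3 | 4-[(2R,3R)-6-hydroxy-3-(pivaloyloxymethyl)-2,3-dihydro-1,4-benzodioxin-2-yl]-2-methoxyphenyl 4-methylbenzenesulfonate | COc1cc([C@H]2Oc3ccc(O)cc3O[C@@H]2COC(=O)C(C)(C)C)ccc1OS(=O)(=O)c1ccc(C)cc1
A8 | alternative 3 | (2R,3R)-3-hydroxy-2-(3-hydroxyphenoxy)-3-[3-methoxy-4-(tosyloxy)phenyl]propyl pivalate | COc1cc([C@@H](O)[C@@H](COC(=O)C(C)(C)C)Oc2cccc(O)c2)ccc1OS(=O)(=O)c1ccc(C)cc1
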